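**Plan**

- Retrosynthesis: cut O1–C2 of the dihydrofuran ring first (ring closure through a p-quinone methide), then C2–H (C2 becomes a ketone), then C9–OAr and C3–C9 (oxa-Michael addition and methylenation, C9 = formaldehyde carbon), and last C3–C3a (ketone α-arylation). This leads to eugenol (used twice), acetovanillone and one CH2 unit.
- Forward: C3–C3a is made by Pd α-arylation; C3–C9 and C9–O follow by methylenation and oxa-Michael addition of eugenol, giving the whole skeleton as a racemic ketone. The only ring formed (O1–C2–C3–C3a–C7a) is closed in the last step.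
- Stereochemistry: C3 (R) comes from a dynamic kinetic resolution during Ru-catalysed asymmetric transfer hydrogenation of the racemic ketone. C2 (S) comes from trans-selective, thermodynamically controlled ring closure through the p-quinone methide.
- Enabling feature: C3 lies between the arene carbon C3a and C2, so with C2 as a carbonyl the C3–H is an α-aryl ketone C–H and the centre racemises. C2 carries the 4-hydroxy-3-methoxyphenyl ring, so O1–C2 forms reversibly via the quinone methide and carbinol epimers or a cis isomer converge on the trans ring.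

Key step: step 6

Remark: the sense of induction in step 6 is assigned from the Noyori–Ikariya model for aryl ketones combined with Felkin–Anh control. If the matched ketone enantiomer proves to be the other one, the (R,R)-catalyst is used instead, since the carbinol centre is erased in step 7 and only C3 is carried through.

**Step 1**
Reactants: 1 eugenol (4-allyl-2-methoxyphenol)
Product: 2 4-allyl-2-bromo-6-methoxyphenol
Conditions: NBS (1.0 equiv), i-Pr2NH (10 mol %), CH2Cl2, 0 °C, dark
Reagents that add atoms: N-bromosuccinimide, O=C1CCC(=O)N1Br
Why: amine-catalysed ortho-selective electrophilic bromination of a phenol should place bromine at the only free position ortho to OH (para is blocked by the allyl group), and the ionic, low-temperature conditions should spare the terminal alkene.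

**Step 2**
Reactants: 2 4-allyl-2-bromo-6-methoxyphenol
Product: 3 5-allyl-1-bromo-3-methoxy-2-(methoxymethoxy)benzene
Conditions: NaH (1.2 equiv), MOMCl (1.3 equiv), THF/DMF, 0 °C to rt
Reagents that add atoms: chloromethyl methyl ether, COCCl
Why: Williamson-type O-alkylation of the hindered phenoxide gives a MOM acetal that should survive the basic steps and leave under the acid that triggers ring closure in step 7.

**Step 3**
Reactants: 4 acetovanillone (1-(4-hydroxy-3-methoxyphenyl)ethan-1-one)
Product: 5 1-[3-methoxy-4-(methoxymethoxy)phenyl]ethan-1-one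
Conditions: K2CO3 (1.5 equiv), MOMCl (1.3 equiv), acetone, 0 °C to rt
Reagents that add atoms: chloromethyl methyl ether, COCCl
Why: O-alkylation of the acidic para-acyl phenol masks the phenoxide, which would otherwise interfere with the enolate chemistry of steps 4 and 5.

**Step 4**
Reactants: 3 5-allyl-1-bromo-3-methoxy-2-(methoxymethoxy)benzene; 5 1-[3-methoxy-4-(methoxymethoxy)phenyl]ethan-1-one
Product: 6 2-[5-allyl-3-methoxy-2-(methoxymethoxy)phenyl]-1-[3-methoxy-4-(methoxymethoxy)phenyl]ethan-1-one
Conditions: Pd2(dba)3 (1.5 mol %), Xantphos (3.6 mol %), NaOtBu (2.2 equiv), THF, 65 °C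
Reagents that add atoms: none
Why: Buchwald–Hartwig–Miura α-arylation of the methyl ketone enolate forms the C3–C3a bond, and with a wide-bite-angle ligand C–C reductive elimination should outrun Heck insertion into the remote allyl group, while the alkoxide is largely consumed as enolate so allyl-to-propenyl isomerisation is not expected.

**Step 5**
Reactants: 6 2-[5-allyl-3-methoxy-2-(methoxymethoxy)phenyl]-1-[3-methoxy-4-(methoxymethoxy)phenyl]ethan-1-one; 1 eugenol
Product: 8 rac-3-(4-allyl-2-methoxyphenoxy)-2-[5-allyl-3-methoxy-2-(methoxymethoxy)phenyl]-1-[3-methoxy-4-(methoxymethoxy)phenyl]propan-1-one, via enone 7 (not isolated)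
Conditions: Me2NCH2NMe2 (3 equiv), Ac2O (3 equiv), DMF, 60 °C; aqueous work-up; then eugenol (1.3 equiv), Cs2CO3 (0.2 equiv), MeCN, 0 °C to rt
Reagents that add atoms: bis(dimethylamino)methane, CN(C)CN(C)C
Why: Mannich-type α-methylenation (Me2N=CH2+ from the aminal and Ac2O, then β-elimination) should give the 2-aryl enone, and phenoxide-catalysed oxa-Michael addition of eugenol then forms the C9–O aryl ether; C3 is formed racemic on purpose because step 6 resolves it dynamically.

**Step 6**
Reactants: 8 rac-3-(4-allyl-2-methoxyphenoxy)-2-[5-allyl-3-methoxy-2-(methoxymethoxy)phenyl]-1-[3-methoxy-4-(methoxymethoxy)phenyl]propan-1-one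
Product: 9 (1S,2R)-3-(4-allyl-2-methoxyphenoxy)-2-[5-allyl-3-methoxy-2-(methoxymethoxy)phenyl]-1-[3-methoxy-4-(methoxymethoxy)phenyl]propan-1-ol
Conditions: RuCl[(S,S)-TsDPEN](p-cymene) (2 mol %), HCO2H (3 equiv)/Et3N (4 equiv), eugenol (0.5 equiv, additive), DMF, 40 °C
Reagents that add atoms: none
Why: This is a Noyori–Ikariya asymmetric transfer hydrogenation with dynamic kinetic resolution: the Ru amide takes H2 from formate and delivers hydride and proton to C=O through the six-membered outer-sphere transition state, while the enantiomers of 8 interconvert through the enol(ate) because the C3–H is both α to the ketone and benzylic to the C3a arene. The closest known reaction type is the ATH-DKR of α-aryl ketones, in particular of isoflavanones, which are the cyclic α-aryl β-aryloxy ketones. No ring is closed in this step. The carbinol centre (1S) is set by the catalyst (CH/π contact of the aroyl ring with p-cymene, as for acetophenone), and the chain C2 (2R, the future C3) by Felkin–Anh matching, the (R)-ketone presenting its aryl group anti to the hydride on the catalyst-preferred face. The step needs enolisation to be faster than reduction of the mismatched (S)-ketone and C=O reduction to be chemoselective over the allyl groups and MOM acetals; the doubly activated C3–H under base-rich formate/Et3N should secure the first, the bifunctional outer-sphere mechanism the second, and the added eugenol should return any retro-oxa-Michael enone 7 to 8. Because the carbinol centre is catalyst-controlled, any mismatched product is the (1S,2S) diastereomer and is removed by chromatography, so the enantiopurity at C3 does not depend on the diastereomer ratio.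

**Step 7**
Reactants: 9 (1S,2R)-3-(4-allyl-2-methoxyphenoxy)-2-[5-allyl-3-methoxy-2-(methoxymethoxy)phenyl]-1-[3-methoxy-4-(methoxymethoxy)phenyl]propan-1-ol
Product: 12 4-[(2S,3R)-5-allyl-3-[(4-allyl-2-methoxyphenoxy)methyl]-7-methoxy-2,3-dihydro-1-benzofuran-2-yl]-2-methoxyphenol (target), via triol 10 (not isolated), via quinone methide 11 (not isolated)
Conditions: 1.25 M HCl in MeOH/THF (1:1), 40 °C; then NaHCO3
Reagents that add atoms: none
Why: acidic methanolysis should remove both MOM acetals and ionise the 4-hydroxybenzylic alcohol to the p-quinone methide (as its O-protonated form), which the neighbouring C7a phenol captures in a 5-exo-trig oxa-1,6-addition; since the O1–C2 bond stays reversible through the quinone methide while C3 is untouched, both carbinol epimers and any cis isomer should converge on the more stable 2,3-trans (2S,3R) ring.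

**Compound list**

1 | eugenol (4-allyl-2-methoxyphenol) | C=CCc1ccc(O)c(OC)c1 | starting material
2 | 4-allyl-2-bromo-6-methoxyphenol | C=CCc1cc(Br)c(O)c(OC)c1 | intermediate
3 | 5-allyl-1-bromo-3-methoxy-2-(methoxymethoxy)benzene | C=CCc1cc(Br)c(OCOC)c(OC)c1 | intermediate
4 | acetovanillone (1-(4-hydroxy-3-methoxyphenyl)ethan-1-one) | CC(=O)c1ccc(O)c(OC)c1 | starting material
5 | 1-[3-methoxy-4-(methoxymethoxy)phenyl]ethan-1-one | CC(=O)c1ccc(OCOC)c(OC)c1 | intermediate
6 | 2-[5-allyl-3-methoxy-2-(methoxymethoxy)phenyl]-1-[3-methoxy-4-(methoxymethoxy)phenyl]ethan-1-one | C=CCc1cc(CC(=O)c2ccc(OCOC)c(OC)c2)c(OCOC)c(OC)c1 | intermediate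
7 | 2-[5-allyl-3-methoxy-2-(methoxymethoxy)phenyl]-1-[3-methoxy-4-(methoxymethoxy)phenyl]prop-2-en-1-one | C=CCc1cc(C(=C)C(=O)c2ccc(OCOC)c(OC)c2)c(OCOC)c(OC)c1 | intermediate (not isolated)
8 | rac-3-(4-allyl-2-methoxyphenoxy)-2-[5-allyl-3-methoxy-2-(methoxymethoxy)phenyl]-1-[3-methoxy-4-(methoxymethoxy)phenyl]propan-1-one | C=CCc1ccc(OCC(C(=O)c2ccc(OCOC)c(OC)c2)c2cc(CC=C)cc(OC)c2OCOC)c(OC)c1 | intermediate
9 | (1S,2R)-3-(4-allyl-2-methoxyphenoxy)-2-[5-allyl-3-methoxy-2-(methoxymethoxy)phenyl]-1-[3-methoxy-4-(methoxymethoxy)phenyl]propan-1-ol | C=CCc1ccc(OC[C@@H](c3cc(CC=C)cc(OC)c3OCOC)[C@H](O)c2ccc(OCOC)c(OC)c2)c(OC)c1 | intermediate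
10 | (1S,2R)-3-(4-allyl-2-methoxyphenoxy)-2-(5-allyl-2-hydroxy-3-methoxyphenyl)-1-(4-hydroxy-3-methoxyphenyl)propan-1-ol | C=CCc1ccc(OC[C@@H](c3cc(CC=C)cc(OC)c3O)[C@H](O)c2ccc(O)c(OC)c2)c(OC)c1 | intermediate (not isolated)
11 | 4-[(2R)-3-(4-allyl-2-methoxyphenoxy)-2-(5-allyl-2-hydroxy-3-methoxyphenyl)propylidene]-2-methoxycyclohexa-2,5-dien-1-one | C=CCc1ccc(OC[C@@H](c3cc(CC=C)cc(OC)c3O)C=C2C=CC(=O)C(OC)=C2)c(OC)c1 | intermediate (not isolated)
12 | 4-[(2S,3R)-5-allyl-3-[(4-allyl-2-methoxyphenoxy)methyl]-7-methoxy-2,3-dihydro-1-benzofuran-2-yl]-2-methoxyphenol | C=CCc1ccc(OC[C@H]2c3cc(CC=C)cc(OC)c3O[C@@H]2c2ccc(O)c(OC)c2)c(OC)c1 | target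

**Step count**

Total steps: 7. Longest linear sequence: 6 steps (1 → 2 → 3 → 6 → 8 → 9 → 12; steps 1, 2, 4, 5, 6, 7).

**Steps most likely to fail**

Step 6. Enolisation of 8 may be too slow relative to reduction, so that the reaction becomes a plain kinetic resolution. The matched/mismatched discrimination may be weak. Material may also leak through base-induced retro-oxa-Michael elimination followed by reduction of the enone. The fallback sets out from 8 and uses the same catalyst under non-epimerising conditions (5:2 HCO2H/Et3N azeotrope, CH2Cl2, 0 to 10 °C) as a catalyst-controlled divergent reduction of the racemate. Both ketone enantiomers are reduced to the (1S)-carbinol, giving 9 and the (1S,2S)-alcohol F1, which are diastereomers and are separated by chromatography. The (1S,2S)-alcohol F1 is re-oxidised with Dess–Martin periodinane to the (S)-ketone, which is racemised with DBU and resubmitted as 8. The fallback returns to the route at 9.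

Step 5. The free enone 7 may oligomerise (hetero-Diels–Alder dimerisation, anionic polymerisation) while it is prepared and concentrated, before eugenol captures it. The fallback sets out from 6. A Mannich reaction with Eschenmoser's salt (CH2=NMe2+ I−, MeCN, rt) gives the isolable Mannich base F2. N-Methylation with MeI gives the trimethylammonium iodide F3. Treatment of F3 with K2CO3 and eugenol in MeCN releases 7 by E1cB elimination at low stationary concentration in the presence of the phenoxide, which adds at once. The fallback returns to the route at 8.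

Step 7. Prolonged exposure of the C2 cation/quinone methide to the acid needed for MOM cleavage may cause loss of the C3 proton (stilbene formation, erosion of the C3 configuration) or Friedel–Crafts capture by the eugenyl ring. The fallback sets out from 9 and separates deprotection from ring closure. Both aryl MOM ethers are cleaved without protic acid (TMSOTf, 2,2′-bipyridyl, CH2Cl2, 0 °C; then water) and triol 10 is isolated. Ring closure then follows under Mitsunobu conditions (PPh3, DIAD, THF, 0 °C), in which the activated 4-hydroxybenzylic alcohol collapses to quinone methide 11 and is captured by the neighbouring phenol under neutral conditions. Any cis isomer is equilibrated to trans through the same quinone methide with a trace of acid. The fallback returns to the route at 12.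

**Further compounds**

F1 | step 6 | (1S,2S)-3-(4-allyl-2-methoxyphenoxy)-2-[5-allyl-3-methoxy-2-(methoxymethoxy)phenyl]-1-[3-methoxy-4-(methoxymethoxy)phenyl]propan-1-ol | C=CCc1ccc(OC[C@H](c3cc(CC=C)cc(OC)c3OCOC)[C@H](O)c2ccc(OCOC)c(OC)c2)c(OC)c1
F2 | step 5 | 2-[5-allyl-3-methoxy-2-(methoxymethoxy)phenyl]-3-(dimethylamino)-1-[3-methoxy-4-(methoxymethoxy)phenyl]propan-1-one | C=CCc1cc(C(CN(C)C)C(=O)c2ccc(OCOC)c(OC)c2)c(OCOC)c(OC)c1
F3 | step 5 | 2-[5-allyl-3-methoxy-2-(methoxymethoxy)phenyl]-3-[3-methoxy-4-(methoxymethoxy)phenyl]-N,N,N-trimethyl-3-oxopropan-1-aminium iodide | C=CCc1cc(C(C[N+](C)(C)C)C(=O)c2ccc(OCOC)c(OC)c2)c(OCOC)c(OC)c1.[I-]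
F0 | step 7 | none | none
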